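**Assumptions.** The target, 3,5,6,7,8,4'-hexamethoxyflavone (C21H22O8), is planar and has no stereocentres, so "single enantiomer" needs no stereocontrol. 1,2,3,4-Tetramethoxybenzene is taken as a catalogue chemical.

## Retrosynthetic overview

1. Ring C (the pyranone) is closed last through the O1–C8a bond by a dehydrogenative C–H/O annulation of 2-methoxy-1,3-diketone 5 (the new step); no phenol is ever made.
2. Diketone 5 comes from C-acylation of α-methoxy ketone 3 with 4-methoxybenzoyl chloride 4 (C2–C3 bond, ring B attached).
3. Ketone 3 comes from ortho-lithiation of 1,2,3,4-tetramethoxybenzene 1 and Weinreb amide 2 (C4–C4a bond; the C3-OMe is carried in from the start).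
4. Ring order: rings A and B are bought intact; ring C is formed last.

## Route

**Step 1**
Reactants: 1, 1,2,3,4-tetramethoxybenzene; 2, N,2-dimethoxy-N-methylacetamide
Product: 3, 2-methoxy-1-(2,3,4,5-tetramethoxyphenyl)ethan-1-one
Conditions: n-BuLi (1.1 eq), TMEDA (1.1 eq), THF, 0 °C → rt, 2 h; then 2, −78 → 0 °C; aq. NH4Cl
Reagents that add atoms: none besides reactant 2 (N,2-dimethoxy-N-methylacetamide, COCC(=O)N(C)OC), which supplies the CH3OCH2C(=O) unit
Why: Directed ortho-metalation at C5 (C5 and C6 are equivalent, each ortho to an OMe) followed by Weinreb ketone synthesis, whose chelated tetrahedral intermediate prevents over-addition; no stereocentre is formed.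

**Step 2**
Reactants: 3, 2-methoxy-1-(2,3,4,5-tetramethoxyphenyl)ethan-1-one; 4, 4-methoxybenzoyl chloride
Product: 5, 2-methoxy-1-(4-methoxyphenyl)-3-(2,3,4,5-tetramethoxyphenyl)propane-1,3-dione (racemic at C2, configurationally labile by enolisation)
Conditions: LiHMDS (2.1 eq), THF, −78 °C, 45 min; then 4 (1.0 eq), −78 → 0 °C; aq. NH4Cl
Reagents that add atoms: none besides reactant 4 (4-methoxybenzoyl chloride, COc1ccc(C(=O)Cl)cc1), which supplies the 4-MeOC6H4C(=O) unit
Why: Claisen-type C-acylation of the chelated lithium (Z)-enolate of an α-alkoxy ketone, with the second equivalent of base deprotonating the more acidic 1,3-diketone product to stop further acylation; the C2 stereocentre is irrelevant because it becomes sp2 in step 3.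

**Step 3**
Reactants: 5, 2-methoxy-1-(4-methoxyphenyl)-3-(2,3,4,5-tetramethoxyphenyl)propane-1,3-dione
Product: 6, 3-methoxytangeretin, i.e. 3,5,6,7,8-pentamethoxy-2-(4-methoxyphenyl)-4H-chromen-4-one (target)
Conditions: 9-mesityl-10-methylacridinium perchlorate (5 mol%), Co(dmgH)2(py)Cl (5 mol%), degassed MeCN (0.05 M, no fluoroalcohol), 450 nm LEDs, Ar, 25 °C, 24 h (−H2)
Reagents that add atoms: none
Why: Proposed new method: an acceptorless photoredox/cobaloxime dehydrogenative C(sp2)–H/O annulation of a 1,3-diketone, in which the excited acridinium (E* ≈ +2.0 V vs SCE) oxidises the tetramethoxyaryl ring (the most electron-rich π-system) to its radical cation, the anisoyl oxygen (keto or enol form) closes a six-membered ring onto C6–H (the only ring C–H it can reach, ortho to one OMe and para to another), and the cobaloxime carries the two electrons and two protons (aryl C–H and the acidic C3–H) to H2 to give the aromatic 4-pyranone, while ipso attack at the ortho-OMe carbon should revert because it cannot rearomatise under net-oxidative, fluoroalcohol-free conditions; the closest known reaction types are acridinium/cobaloxime arene C–H amination with H2 evolution, photoredox or anodic dehydrogenative lactonisation of 2-arylbenzoic acids, and FeCl3-mediated oxidative enol-O/arene C–H closure of electron-rich α-aryl ketones to benzofurans.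

## Compound list

1 | 1,2,3,4-tetramethoxybenzene | COc1ccc(OC)c(OC)c1OC | starting material
2 | N,2-dimethoxy-N-methylacetamide | COCC(=O)N(C)OC | starting material
3 | 2-methoxy-1-(2,3,4,5-tetramethoxyphenyl)ethan-1-one | COCC(=O)c1cc(OC)c(OC)c(OC)c1OC | intermediate
4 | 4-methoxybenzoyl chloride | COc1ccc(C(=O)Cl)cc1 | starting material
5 | 2-methoxy-1-(4-methoxyphenyl)-3-(2,3,4,5-tetramethoxyphenyl)propane-1,3-dione (racemic) | COc1ccc(C(=O)C(OC)C(=O)c2cc(OC)c(OC)c(OC)c2OC)cc1 | intermediate
6 | 3-methoxytangeretin (3,5,6,7,8-pentamethoxy-2-(4-methoxyphenyl)-4H-chromen-4-one) | COc1ccc(-c2oc3c(OC)c(OC)c(OC)c(OC)c3c(=O)c2OC)cc1 | target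

## Summary

Total step count: 3. Longest linear sequence: 3.

**Steps most likely to fail**

1. **Step 3 (proposed new annulation).** The main risks are ipso attack at the ortho-OMe carbon, over-oxidation of the A ring to a 5,8-quinone, or no cyclisation from the keto tautomer. Ipso attack would give the 5-demethoxy flavone by cation-radical SNAr, or a quinone monoketal.
 Fallback (known chemistry, phenol-first approach):
 - Lithiate 1, then B(OMe)3 and H2O2, to give 2,3,4,5-tetramethoxyphenol.
 - Ortho-acylate with methoxyacetic anhydride/BF3·OEt2 (or Hoesch with methoxyacetonitrile) to give 1-(2-hydroxy-3,4,5,6-tetramethoxyphenyl)-2-methoxyethanone.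
 - Run an Allan–Robinson condensation with 4-methoxybenzoic anhydride and sodium 4-methoxybenzoate at about 180 °C to give 6. The alternative is O-anisoylation, Baker–Venkataraman rearrangement (KOH/pyridine), then H2SO4/AcOH cyclodehydration.

2. **Step 2 (C-acylation).** The risk is O-acylation or double acylation of the α-methoxy enolate.
 Fallback: aldol addition of the lithium enolate of 3 to 4-methoxybenzaldehyde, then Dess–Martin oxidation of the β-hydroxy ketone to 5. This two-step redox approach has no O-acylation pathway.

3. **Step 1 (ortho-lithiation/Weinreb acylation).** The risk is incomplete metalation, or the aryllithium enolising amide 2.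
 Fallback: Friedel–Crafts acylation of 1 with methoxyacetyl chloride and SnCl4 in CH2Cl2 at 0 °C. This is an SEAr approach; AlCl3 is avoided to prevent demethylation of the OMe ortho to the new ketone.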